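# Proposed synthesis of CNP0197219.1 by enone–enol ether photocycloaddition and strain-driven pinacol ring expansion

Atom labels used throughout: ring A is C1 (quaternary, carries C12H2OAc)–C2H2–C3H(OAc)–C4H(OH)–C5Me2–C6 (quaternary). The cage is C6, C7H2, the cyclopropane C8H–C9H–C10(Me) and C11H(OAc), joined by C6–C7, C7–C8, C9–C1, C10–C11 and C11–C6.

## The problem

The target is a cyclohexane (ring A) fused along C1–C6 to a tricyclo[2.2.1.0(2,6)]heptane cage: C6 is tied by three one-carbon arms (C1, C7, C11) to the cyclopropane C8–C9–C10. C1, C5, C6 and C10 are fully substituted, and C5–C6–C1 are contiguous. Of the eight stereocentres, C6, C8, C9 and C10 follow from the cage once it exists. The free choices are C1 (C2 on the side of C11, C12 on the side of C7), C11 (acetoxy over C7, hydrogen toward ring A) and the cis C3/C4 diol, which lies on the ring A face that carries C7 and C12. C4 can come from the chiral pool and set C3 by chelation. The C3/C4 pair, locked in a cis-fused acetonide next to the C5 gem-dimethyl group, can then decide the face on which C1–C6 forms and so the absolute sense of the whole cage. C11 can only be set after the cage shields one of its faces. The C11 acetate is a cyclopropylcarbinyl ester that ionises under acid, and the free, hindered C4 hydroxyl sits next to an acetate. Any strained intermediate with an oxygen β to a ketone can open by retro-aldol, and a cation at C9 would rearrange. The feature that makes a short key step possible is that the quaternary pair C1–C6 lies in the five-membered ring C1–C6–C11–C10–C9. If C10 is inserted last, C1, C6, C11 and C9 form a cyclobutane, the [2+2] adduct of a C6=C11 enone and a C1=C9 alkene tethered through C2–C5, which is ring A itself.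

## Retrosynthesis

**Ester pattern (39 from 38 and 37).** The C3 acetate is cut last. Diol 38 comes from acetonide 37, so the only late selectivity asked for is acetylation of the C3 hydroxyl in preference to the C4 hydroxyl, which is flanked by the quaternary C5.

**C11–O bond (37 from 35, 34 and 33).** The C11–O bond is cut with inversion. Hydride can reach a C11 ketone only over C7, which gives the hydroxyl on the ring A side, and SN2 at a carbon between two quaternary centres is not possible. Because C11 is cyclopropylcarbinyl once the cage is complete, the epimeric alcohol 35 can be ionised as its mesylate and captured by acetate from the open C7 face. Alcohol 35 comes from diol 34 and the dibenzyl ether 33.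

**C8–C9 bond (33 from 31 and 30).** The cyclopropane bond opposite C10 is cut to a carbene at C9 inserting into the endo C8–H bond of a bicyclo[2.2.1]heptane. A cationic closure at C9 is rejected because Wagner–Meerwein shift to the tertiary C10 would win. The precursor ketone 30 (through hydrazone 31) has lost the three-membered ring, and two of the cage stereocentres (C8, C9) vanish with it. The forward step needs a carbene without α-hydrogen and a C8–H bond held under it.

**Oxidation-state adjustments (30 from 26).** The C11 ketone of 26 must be reduced and masked (27, 28) before C9 is oxidised (29, 30). A non-enolisable 2,7-dione would be cleaved by hydrazine.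

**C9–C10 bond (26 from 25 and 24).** The C9–C10 bond is cut and C9–C11 restored, a pinacol-type 1,2-shift run backwards. This turns the bicyclo[2.2.1]heptan-7-one 26 into the cyclobutane-fused cyclopentanone 24 and removes the C10 methyl, which is added as MeLi. The forward reaction needs a cation at C10, a donor oxygen on C11 and the strain of the four-membered ring.

**C1–C6 and C9–C11 bonds (24 from 23).** Both bonds are cut at once, the retron of an intramolecular enone–alkene [2+2] photocycloaddition. The precursor 23 has one ring instead of three and only the two stereocentres C3 and C4. No other cut removes the contiguous C5–C6–C1 congestion in one step. The forward reaction must close "straight" (C6–C1, C11–C9) and on the enone face opposite the acetonide.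

**Enone and enol ether (23 from 22, 21 and 19).** Both silyl enol ethers are made from one dione–aldehyde 22. Compound 22 is the oxidation product of α-ketol 21, itself the acyloin of glutarate 19. The C9 alcohol of 19 comes from hydroboration of the 1,1-disubstituted alkene of 18.

**C6–C7 and C10–C11 bonds (18 from 16 and 17; 16 from 12).** The cyclopentane is cut at C10–C11 (acyloin) and C6–C7 (Michael addition of ester 16 to methyl acrylate 17). C6 itself is inserted between C5 and the carboxyl carbon of acid 12 by Arndt–Eistert homologation, which avoids substitution at a neopentyl carbon.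

**C2–C3 bond and the C3 stereocentre (12 from 10, 9, 8, 6 and 3).** C2–C3 is cut to Weinreb amide 6 and the allyl Grignard reagent 7 made from chloride 3. Ketone 8 is reduced under chelation control to the anti diol 9. Addition of 7 to an aldehyde would give the syn diol under the same chelation, hence the detour through the ketone.

**Starting materials (6 from 5 and 4; 3 from 1 and 2).** (R)-Pantolactone 4 supplies C3, C4, C5 with its methyls and C11. Dichloride 1 and benzyl alcohol 2 supply C2, C1, C9, C12 and the C12 protecting group.

## Roads not taken

**Alternative 1:** The cut is C1–C2, made on a finished cage. In the forward key step Bu3SnH turns the bromoacetal A2, hung on the C11 oxygen, into a C2 radical that adds to the exocyclic alkenylboronate at C1 (Ueno–Stork cyclisation). This gives the cage-fused ethoxytetrahydropyran A1 with a C12 boronate for later oxidation.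
- Merits: the tether delivers C2 to C1 from the C11 side with certainty, the reaction is thermal and needs no dilution, and the boronate is a clean C12 hydroxyl equivalent.
- Weak points: the whole cage with the C5–C6 quaternary link must already exist, so the hardest bond set is left unsolved. The tether works only if the C11 oxygen points toward C1, the epimer of the target, so C11 must be inverted afterwards. Ring A still has to be closed at C3–C4 with two new stereocentres late in the route.
- Comparison: in certainty of the C1 configuration this road is better than the chosen one, which relies on a conformational preference. The chosen plan sets against this that it makes C1, C6 and C11 and two rings in one step and carries C3/C4 from the chiral pool.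

**Alternative 2:** The cuts are C9–C10 and C11–O. In the forward key step anodic oxidation of the norbornene carboxylic acid A4 in buffered acetic acid (Hofer–Moest conditions) gives the C9 cation. The C10=C11 alkene captures it (homoallyl to cyclopropylcarbinyl) and acetate adds at C11 to give A3.
- Merits: cyclopropane and C11 acetate arise together. A3 is the same compound as 37 of the chosen route, so this end-game would replace steps 19–27 by one step and is clearly shorter there.
- Weak points: A4 must contain the C1–C6 quaternary pair, ring A and a bridgehead-substituted norbornene, for which this road offers no construction. The secondary C9 cation next to the quaternary C1 can shift C2, C6 or C12 before the alkene reaches it. Acetate can also enter at C9 or C8.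
- Comparison: the chosen plan is longer at the end. It sets against this a secure entry to the quaternary pair and a cyclopropane closure that is fixed by geometry (carbene insertion) and not by cation partitioning. The facial preference of acetate at C11 is the same question in both routes.

**Alternative 3:** The cut is C5–C6. In the forward key step, heating the cyclopenta-fused dihydropyran A6 makes its 2-methylpropenyl group at C3 bond to C6 while O–C3 breaks (Claisen rearrangement), giving the spiro[4.5]decenone A5.
- Merits: a thermal, stereospecific step that forms the bond between two quaternary carbons and relays C3 to C6. The C3=C4 alkene allows the diol to be introduced late without protecting groups.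
- Weak points: both termini are fully substituted, so the rearrangement is slow and must pass through a ring-constrained transition state. C1 must be made enantiopure beforehand as a quaternary centre with two similar CH2X arms. After the key step C9–C11, C9–C10 and C8–C9 are all still open, so the cage costs three further C–C bond formations and the face of the later dihydroxylation is uncontrolled.
- Comparison: this road is at least as reliable as a photochemical step for the one bond it makes, but it builds ring A only. The chosen step closes ring A and the cyclobutane together and leaves a single skeletal shift and one C–H insertion to finish the cage.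

Key step: step 16

Assumption: silyl enol ether 23 is used as an E/Z mixture and several intermediates as epimer mixtures at centres that are erased later (C6 and C1 in 18–22, C9 in 24–29, C10 in 25). None of these affects the stereochemical outcome.

## Route

Step 1
Reactants: 1 3-chloro-2-(chloromethyl)prop-1-ene; 2 benzyl alcohol
Product: 3 benzyl 2-(chloromethyl)prop-2-enyl ether
Conditions: NaH, THF, 0 to 20 °C, 1 in excess
Reagents that add atoms: none
Why: Williamson ether synthesis at an allylic chloride; an excess of the symmetric dichloride holds the reaction at mono-substitution.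

Step 2
Reactants: 4 (R)-pantolactone
Product: 5 (2R)-2,4-dihydroxy-N-methoxy-N,3,3-trimethylbutanamide
Conditions: MeNH(OMe)·HCl, AlMe3, CH2Cl2, 0 to 20 °C
Reagents that add atoms: N,O-dimethylhydroxylamine hydrochloride, CNOC.Cl
Why: Aminolysis of the lactone by the aluminium amide (Weinreb amide formation); the C4 stereocentre is not touched.

Step 3
Reactants: 5 Weinreb amide diol
Product: 6 (2R)-4-(tert-butyldimethylsilyloxy)-2-hydroxy-N-methoxy-N,3,3-trimethylbutanamide
Conditions: tBuMe2SiCl, imidazole, CH2Cl2, 0 °C
Reagents that add atoms: tert-butyldimethylsilyl chloride, CC(C)(C)[Si](C)(C)Cl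
Why: Silylation selective for the primary hydroxyl over the hindered secondary one; it leaves only the 1,2-diol free when the acetonide is made in step 6.

Step 4
Reactants: 6 silylated Weinreb amide; 3 benzyl 2-(chloromethyl)prop-2-enyl ether
Product: 8 (3R)-6-(benzyloxymethyl)-1-(tert-butyldimethylsilyloxy)-3-hydroxy-2,2-dimethylhept-6-en-4-one, via allylmagnesium chloride 7 (not isolated)
Conditions: Mg, THF, 0 °C; then 6, THF, −78 to 0 °C; NH4Cl (aq)
Reagents that add atoms: magnesium, [Mg] (in intermediate 7 only)
Why: Grignard addition to a Weinreb amide stops at the ketone because the chelated tetrahedral adduct survives until work-up; the first equivalent of 7 only deprotonates the C4 hydroxyl, and either allyl terminus gives the same product.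

Step 5
Reactants: 8 α-hydroxy ketone
Product: 9 (3R,4S)-6-(benzyloxymethyl)-1-(tert-butyldimethylsilyloxy)-2,2-dimethylhept-6-ene-3,4-diol
Conditions: Zn(BH4)2, Et2O, −20 °C
Reagents that add atoms: none
Why: Chelation-controlled reduction of an α-hydroxy ketone: zinc bridges the C3 carbonyl and the C4 oxygen and hydride enters anti to the tert-alkyl group on C4, setting C3 as S (anti diol, the future cis diol of ring A).

Step 6
Reactants: 9 anti diol
Product: 10 silyl ether of the (4R,5S)-acetonide, cis-4,5-disubstituted 2,2-dimethyl-1,3-dioxolane
Conditions: Me2C(OMe)2, PPTS (cat.), CH2Cl2, 20 °C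
Reagents that add atoms: 2,2-dimethoxypropane, COC(C)(C)OC
Why: Acid-catalysed transketalisation; only the 1,2-diol is free, so the cis-dioxolane is the only acetonide that can form.

Step 7
Reactants: 10 silyl ether acetonide
Product: 11 2-[(4R,5S)-5-[2-(benzyloxymethyl)prop-2-enyl]-2,2-dimethyl-1,3-dioxolan-4-yl]-2-methylpropan-1-ol
Conditions: Bu4NF, THF, 20 °C
Reagents that add atoms: none
Why: Fluoride cleavage of the primary silyl ether; acetal, alkene and benzyl ether are inert.

Step 8
Reactants: 11 primary alcohol
Product: 12 2-[(4R,5S)-5-[2-(benzyloxymethyl)prop-2-enyl]-2,2-dimethyl-1,3-dioxolan-4-yl]-2-methylpropanoic acid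
Conditions: TEMPO (cat.), PhI(OAc)2, MeCN/H2O, 20 °C
Reagents that add atoms: water, O
Why: Nitroxyl-catalysed oxidation of a primary alcohol through the aldehyde hydrate to the acid; the near-neutral medium spares the acetonide, and the carboxyl carbon is the future C11.

Step 9
Reactants: 12 carboxylic acid
Product: 14 1-diazo-3-[(4R,5S)-5-[2-(benzyloxymethyl)prop-2-enyl]-2,2-dimethyl-1,3-dioxolan-4-yl]-3-methylbutan-2-one, via acid chloride 13 (not isolated)
Conditions: (COCl)2, DMF (cat.), CH2Cl2, 0 °C; then CH2N2, Et2O, 0 °C
Reagents that add atoms: diazomethane, C=[N+]=[N-]; oxalyl chloride, O=C(Cl)C(Cl)=O (chlorine of intermediate 13 only)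
Why: Acylation of diazomethane by the acid chloride, the first half of an Arndt–Eistert homologation; the acid has no α-hydrogen, so no ketene can form from the chloride.

Step 10
Reactants: 14 diazoketone
Product: 16 methyl 3-[(4R,5S)-5-[2-(benzyloxymethyl)prop-2-enyl]-2,2-dimethyl-1,3-dioxolan-4-yl]-3-methylbutanoate, via ketene 15 (not isolated)
Conditions: hν (Pyrex), MeOH, 20 °C
Reagents that add atoms: methanol, CO
Why: Photochemical Wolff rearrangement: the tertiary C5 migrates to the diazo carbon and methanol traps the ketene; the new CH2 is C6.

Step 11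
Reactants: 16 methyl ester; 17 methyl acrylate
Product: 18 dimethyl 2-[2-[(4R,5S)-5-[2-(benzyloxymethyl)prop-2-enyl]-2,2-dimethyl-1,3-dioxolan-4-yl]propan-2-yl]pentanedioate (both C6 epimers)
Conditions: LiN(iPr)2, THF, −78 °C; then 17, −78 °C; NH4Cl (aq)
Reagents that add atoms: none
Why: Michael addition of the lithium ester enolate to the acrylate forms C6–C7; the new centre at C6 is of no consequence because C6 becomes trigonal in step 14.

Step 12
Reactants: 18 glutarate
Product: 19 dimethyl 2-[2-[(4R,5S)-5-[3-(benzyloxy)-2-(hydroxymethyl)propyl]-2,2-dimethyl-1,3-dioxolan-4-yl]propan-2-yl]pentanedioate (epimers at C1 and C6)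
Conditions: 9-BBN, THF, 20 °C; then H2O2, NaOAc (aq), 0 °C
Reagents that add atoms: hydrogen peroxide, OO
Why: Anti-Markovnikov hydroboration–oxidation of the 1,1-disubstituted alkene gives the C9 alcohol; 9-BBN does not reduce esters and the buffered work-up does not hydrolyse them.

Step 13
Reactants: 19 hydroxy glutarate
Product: 21 α-ketol, 2-hydroxy-3-substituted cyclopentanone with free C9 hydroxyl (in equilibrium with its C10-hydroxy regioisomer), via tris(trimethylsilyl) enediol ether 20 (not isolated)
Conditions: Na, Me3SiCl, toluene, 110 °C; then MeOH, K2CO3 (cat.), 0 °C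
Reagents that add atoms: chlorotrimethylsilane, C[Si](C)(C)Cl (silyl groups of intermediate 20 only)
Why: Acyloin condensation of a glutarate with in situ silylation of the enediolate, the standard entry to five-membered acyloins, forms C10–C11; methanolysis frees the ketol and the primary alcohol.

Step 14
Reactants: 21 α-ketol
Product: 22 diosphenol aldehyde, 2-hydroxycyclopent-2-enone (C10 carbonyl, C11 hydroxyl, C6 substituted) with C9 aldehyde
Conditions: Dess–Martin periodinane, NaHCO3, CH2Cl2, 0 to 20 °C
Reagents that add atoms: none
Why: Dess–Martin oxidation converts the ketol into the 1,2-dione and the primary alcohol into the aldehyde in one operation; the dione rests as its more substituted enol.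

Step 15
Reactants: 22 diosphenol aldehyde
Product: 23 2-(tert-butyldimethylsilyloxy)cyclopent-2-enone with tethered C1=C9 tert-butyldimethylsilyl enol ether (E/Z mixture)
Conditions: tBuMe2SiOTf, Et3N, CH2Cl2, −78 to −40 °C
Reagents that add atoms: tert-butyldimethylsilyl trifluoromethanesulfonate, CC(C)(C)[Si](C)(C)OS(=O)(=O)C(F)(F)F
Why: O-silylation of the acidic enol and soft enolisation of the α-branched aldehyde by silyl triflate and amine; no free enolate is formed, so benzyl oxide is not expelled from the β-position.

Step 16
Reactants: 23 bis-silyl photosubstrate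
Product: 24 tricyclic cyclobutane photoadduct (C10 ketone, C11 and C9 silyl ethers, C12 benzyl ether, C3/C4 acetonide)
Conditions: hν (350–366 nm, Pyrex), degassed CH2Cl2, high dilution, −20 °C
Reagents that add atoms: none
Why: Excitation and intersystem crossing give the enone triplet, whose β-carbon C6 bonds to C1 and closes ring A in a 6-exo mode through the four-atom tether C2–C5; the resulting 1,4-biradical (C11 captodative, C9 oxygen-stabilised) then collapses after spin inversion to close C11–C9 and the cyclobutane. The closest known reaction type is the intramolecular enone–alkene [2+2] photocycloaddition of 2-oxygenated cycloalkenones with enol ether partners attached at the β-carbon. The straight mode is required and is secured by ring size, since C6–C9 bonding would need a seven-membered ring and first bonding at C11 a seven- or eight-membered one. C1, C6 and C11 are set together: a cyclobutane fused to a five- and a six-membered ring closes only cis at both fusions, which puts C7 and C12 on one face and C2 and C5 on the other. The enone face, and with it the absolute sense of C1, C6 and C11, is controlled by C3/C4: A(1,2) strain with the C11 silyloxy group holds C4 anti to C11 about C5–C6, and in the chair-like fold the cis-acetonide places its C4 oxygen axial and its C3 oxygen equatorial, because the other chair would set the C3 oxygen syn-axial to a C5 methyl and to C9. This fold delivers the cyclobutane to the face opposite the acetonide. C9 is not controlled and need not be, as it is oxidised in step 22. Dilution suppresses dimerisation, and light above 340 nm leaves the benzyl and silyl groups unexcited.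

Step 17
Reactants: 24 photoadduct
Product: 25 tertiary C10 alcohol (C10 methyl carbinol, either epimer)
Conditions: MeLi, CeCl3, THF, −78 °C
Reagents that add atoms: methyllithium, [Li]C
Why: 1,2-addition of the organocerium reagent to a hindered, enolisable cyclopentanone; the configuration of the carbinol is irrelevant because C10 becomes cationic in step 18.

Step 18
Reactants: 25 tertiary alcohol
Product: 26 bicyclo[2.2.1]heptan-7-one (C11 ketone, C10 methyl bridgehead, C9 silyl ether)
Conditions: Me3SiOTf (10 mol %), CH2Cl2, −78 to −40 °C; Et3N quench
Reagents that add atoms: none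
Why: Pinacol-type (semipinacol) ring expansion: ionisation at C10, 1,2-shift of C9 from C11 to C10 driven by cyclobutane strain and by the silyloxy donor on C11, then loss of the silyl group from the oxocarbenium ion. A fragmentation–reclosure (retro-aldol/aldol) path through the C9 oxocarbenium ion and the C10=C11 enol ether gives the same ketone. C10 is set by the suprafacial shift within the bicycle.

Step 19
Reactants: 26 bridging ketone
Product: 27 C11 alcohol, hydroxyl syn to the C1–C9 bridge (C11 epimer of the target)
Conditions: NaBH4, MeOH/THF, 0 °C
Reagents that add atoms: none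
Why: Hydride reduction of the strained bridging ketone; hydride arrives over the unsubstituted C7–C8 bridge, away from ring A, so the hydroxyl points toward ring A. This epimer is corrected in step 27.

Step 20
Reactants: 27 C11 alcohol
Product: 28 C11 benzyl ether
Conditions: KH, BnBr, Bu4NI (cat.), THF, 0 to 20 °C
Reagents that add atoms: benzyl bromide, BrCc1ccccc1
Why: Williamson benzylation of the potassium alkoxide; the ether masks C11 while C9 is oxidised and turned into a carbene, and it leaves with the C12 benzyl group in step 25.

Step 21
Reactants: 28 silyl ether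
Product: 29 C9 alcohol
Conditions: Bu4NF, THF, 50 °C
Reagents that add atoms: none
Why: Fluoride desilylation; attack is at silicon, so the congestion at C9 only slows the reaction.

Step 22
Reactants: 29 C9 alcohol
Product: 30 C9 ketone (bicyclo[2.2.1]heptan-2-one flanked by quaternary C1 and C10)
Conditions: Dess–Martin periodinane, NaHCO3, CH2Cl2, 20 °C
Reagents that add atoms: none
Why: Dess–Martin oxidation of a hindered secondary alcohol; the ketone has no α-hydrogen and cannot epimerise or condense.

Step 23
Reactants: 30 C9 ketone
Product: 31 C9 hydrazone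
Conditions: N2H4·H2O (excess), AcOH (cat.), n-BuOH, 110 °C
Reagents that add atoms: hydrazine, NN
Why: Hydrazone formation; hydrazine is the smallest nitrogen nucleophile for a carbonyl flanked by two quaternary carbons, and the basic medium keeps the acetonide and both ethers intact.

Step 24
Reactants: 31 hydrazone
Product: 33 cage dibenzyl ether acetonide (cyclopropane C8–C9–C10 closed), via C9 diazoalkane 32 (not isolated)
Conditions: HgO, Na2SO4, toluene, 20 to 110 °C
Reagents that add atoms: none
Why: Oxidation of the hydrazone to the diazoalkane and thermal loss of N2 give the C9 carbene, which has no α-hydrogen and inserts into the endo C8–H bond held beneath it, the 1,3-insertion known from bicyclo[2.2.1]heptan-2-ylidenes (camphor hydrazone to tricyclene). C8 and C9 follow from the cage.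

Step 25
Reactants: 33 dibenzyl ether
Product: 34 cage diol (C11 and C12 hydroxyls, acetonide)
Conditions: H2 (1 atm), Pd/C, EtOAc, 20 °C
Reagents that add atoms: none
Why: Hydrogenolysis of both benzyl ethers; the cyclopropane carries no activating group and should survive Pd/C at atmospheric pressure.

Step 26
Reactants: 34 diol
Product: 35 C12 acetate with free C11 hydroxyl
Conditions: Ac2O, pyridine, CH2Cl2, 0 °C
Reagents that add atoms: acetic anhydride, CC(=O)OC(C)=O
Why: Acetylation selective for the primary hydroxyl; the C11 hydroxyl between two quaternary carbons and under ring A reacts far more slowly.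

Step 27
Reactants: 35 C11 alcohol
Product: 37 C11,C12-diacetate acetonide with the C11 configuration of the target, via C11 mesylate 36 (not isolated)
Conditions: MeSO2Cl, Et3N, CH2Cl2, −20 °C; then AcOH, KOAc, 40 °C
Reagents that add atoms: acetic acid, CC(=O)O; methanesulfonyl chloride, CS(Cl)(=O)=O (in intermediate 36 only)
Why: Mesylation through the small sulfene, then buffered acetolysis. The cyclopropylcarbinyl mesylate ionises with help of the C8–C10 bond, and acetic acid attacks C11 of the delocalised cation from the open face over C7, anti to the leaving group, so C11 is inverted.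

Step 28
Reactants: 37 diacetate acetonide
Product: 38 C3,C4-diol C11,C12-diacetate
Conditions: AcOH/H2O (4:1), 40 °C
Reagents that add atoms: none
Why: Mild acid hydrolysis of the acetonide; an acetate is too poor a leaving group for C11 to ionise under these conditions.

Step 29
Reactants: 38 diol
Product: 39 CNP0197219.1
Conditions: Ac2O (1.1 equiv), pyridine, CH2Cl2, −20 to 0 °C
Reagents that add atoms: acetic anhydride, CC(=O)OC(C)=O
Why: Mono-acetylation of the cis diol at the less hindered C3 hydroxyl; the C4 hydroxyl next to the quaternary C5 is the slower one.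

## Compound list

1 | 3-chloro-2-(chloromethyl)prop-1-ene | C=C(CCl)CCl | starting material
2 | benzyl alcohol | OCc1ccccc1 | starting material
3 | benzyl 2-(chloromethyl)prop-2-enyl ether | C=C(CCl)COCc1ccccc1 | intermediate
4 | (R)-pantolactone | CC1(C)COC(=O)[C@@H]1O | starting material
5 | (2R)-2,4-dihydroxy-N-methoxy-N,3,3-trimethylbutanamide | CON(C)C(=O)[C@H](O)C(C)(C)CO | intermediate
6 | (2R)-4-(tert-butyldimethylsilyloxy)-2-hydroxy-N-methoxy-N,3,3-trimethylbutanamide | CON(C)C(=O)[C@H](O)C(C)(C)CO[Si](C)(C)C(C)(C)C | intermediate
7 | [2-(benzyloxymethyl)prop-2-enyl]magnesium chloride | C=C(C[Mg]Cl)COCc1ccccc1 | intermediate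
8 | (3R)-6-(benzyloxymethyl)-1-(tert-butyldimethylsilyloxy)-3-hydroxy-2,2-dimethylhept-6-en-4-one | c1ccccc1COCC(=C)CC(=O)[C@H](O)C(C)(C)CO[Si](C)(C)C(C)(C)C | intermediate
9 | (3R,4S)-6-(benzyloxymethyl)-1-(tert-butyldimethylsilyloxy)-2,2-dimethylhept-6-ene-3,4-diol | c1ccccc1COCC(=C)C[C@H](O)[C@H](O)C(C)(C)CO[Si](C)(C)C(C)(C)C | intermediate
10 | tert-butyl[2-[(4R,5S)-5-[2-(benzyloxymethyl)prop-2-enyl]-2,2-dimethyl-1,3-dioxolan-4-yl]-2-methylpropoxy]dimethylsilane | c1ccccc1COCC(=C)C[C@@H]1OC(C)(C)O[C@@H]1C(C)(C)CO[Si](C)(C)C(C)(C)C | intermediate
11 | 2-[(4R,5S)-5-[2-(benzyloxymethyl)prop-2-enyl]-2,2-dimethyl-1,3-dioxolan-4-yl]-2-methylpropan-1-ol | c1ccccc1COCC(=C)C[C@@H]1OC(C)(C)O[C@@H]1C(C)(C)CO | intermediate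
12 | 2-[(4R,5S)-5-[2-(benzyloxymethyl)prop-2-enyl]-2,2-dimethyl-1,3-dioxolan-4-yl]-2-methylpropanoic acid | c1ccccc1COCC(=C)C[C@@H]1OC(C)(C)O[C@@H]1C(C)(C)C(=O)O | intermediate
13 | acid chloride of 12 | c1ccccc1COCC(=C)C[C@@H]1OC(C)(C)O[C@@H]1C(C)(C)C(=O)Cl | intermediate
14 | 1-diazo-3-[(4R,5S)-5-[2-(benzyloxymethyl)prop-2-enyl]-2,2-dimethyl-1,3-dioxolan-4-yl]-3-methylbutan-2-one | c1ccccc1COCC(=C)C[C@@H]1OC(C)(C)O[C@@H]1C(C)(C)C(=O)C=[N+]=[N-] | intermediate
15 | 3-[(4R,5S)-5-[2-(benzyloxymethyl)prop-2-enyl]-2,2-dimethyl-1,3-dioxolan-4-yl]-3-methylbut-1-en-1-one (ketene) | c1ccccc1COCC(=C)C[C@@H]1OC(C)(C)O[C@@H]1C(C)(C)C=C=O | intermediate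
16 | methyl 3-[(4R,5S)-5-[2-(benzyloxymethyl)prop-2-enyl]-2,2-dimethyl-1,3-dioxolan-4-yl]-3-methylbutanoate | c1ccccc1COCC(=C)C[C@@H]1OC(C)(C)O[C@@H]1C(C)(C)CC(=O)OC | intermediate
17 | methyl acrylate | C=CC(=O)OC | starting material
18 | dimethyl 2-[2-[(4R,5S)-5-[2-(benzyloxymethyl)prop-2-enyl]-2,2-dimethyl-1,3-dioxolan-4-yl]propan-2-yl]pentanedioate, C6 epimers | c1ccccc1COCC(=C)C[C@@H]1OC(C)(C)O[C@@H]1C(C)(C)C(CCC(=O)OC)C(=O)OC | intermediate
19 | dimethyl 2-[2-[(4R,5S)-5-[3-(benzyloxy)-2-(hydroxymethyl)propyl]-2,2-dimethyl-1,3-dioxolan-4-yl]propan-2-yl]pentanedioate, C1 and C6 epimers | c1ccccc1COCC(CO)C[C@@H]1OC(C)(C)O[C@@H]1C(C)(C)C(CCC(=O)OC)C(=O)OC | intermediate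
20 | 1,2-bis(trimethylsilyloxy)cyclopentene carrying at C6 the (C3S,C4R)-acetonide chain with C9 trimethylsilyl ether | c1ccccc1COCC(CO[Si](C)(C)C)C[C@@H]1OC(C)(C)O[C@@H]1C(C)(C)C1CCC(O[Si](C)(C)C)=C1O[Si](C)(C)C | intermediate
21 | α-ketol: 2-hydroxycyclopentanone (C10 carbonyl, C11 hydroxyl) carrying at C6 the (C3S,C4R)-acetonide chain with C9 hydroxyl; used with its C10-hydroxy regioisomer | c1ccccc1COCC(CO)C[C@@H]1OC(C)(C)O[C@@H]1C(C)(C)C1CCC(=O)C1O | intermediate
22 | diosphenol aldehyde: 2-hydroxycyclopent-2-enone substituted at C6 by the (C3S,C4R)-acetonide chain ending in the C9 aldehyde | c1ccccc1COCC(C=O)C[C@@H]1OC(C)(C)O[C@@H]1C(C)(C)C1=C(O)C(=O)CC1 | intermediate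
23 | 2-(tert-butyldimethylsilyloxy)cyclopent-2-enone with tethered C1=C9 silyl enol ether, (C3S,C4R)-acetonide, C12 benzyl ether | c1ccccc1COCC(=CO[Si](C)(C)C(C)(C)C)C[C@@H]1OC(C)(C)O[C@@H]1C(C)(C)C1=C(O[Si](C)(C)C(C)(C)C)C(=O)CC1 | intermediate
24 | tricyclic cyclobutane photoadduct: cyclobutane C1–C6–C11–C9 cis-fused to ring A and to the C10 cyclopentanone, acetonide anti to the cyclobutane, C9 either epimer | c1ccccc1COC[C@]12C[C@@H]3OC(C)(C)O[C@@H]3C(C)(C)[C@]14CCC(=O)[C@]4(O[Si](C)(C)C(C)(C)C)C2O[Si](C)(C)C(C)(C)C | intermediate
25 | C10 methyl carbinol of 24, either C10 epimer | c1ccccc1COC[C@]12C[C@@H]3OC(C)(C)O[C@@H]3C(C)(C)[C@]14CCC(C)(O)[C@]4(O[Si](C)(C)C(C)(C)C)C2O[Si](C)(C)C(C)(C)C | intermediate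
26 | bicyclo[2.2.1]heptan-7-one: C11 ketone bridging C6 and C10, C10 methyl, C9 silyl ether, ring A fused at C1–C6 | c1ccccc1COC[C@]12C[C@@H]3OC(C)(C)O[C@@H]3C(C)(C)[C@]14CC[C@@](C)(C4=O)C2O[Si](C)(C)C(C)(C)C | intermediate
27 | C11 alcohol of 26, hydroxyl syn to the C1–C9 bridge | c1ccccc1COC[C@]12C[C@@H]3OC(C)(C)O[C@@H]3C(C)(C)[C@]14CC[C@@](C)([C@@H]4O)C2O[Si](C)(C)C(C)(C)C | intermediate
28 | C11 benzyl ether of 27 | c1ccccc1COC[C@]12C[C@@H]3OC(C)(C)O[C@@H]3C(C)(C)[C@]14CC[C@@](C)([C@@H]4OCc4ccccc4)C2O[Si](C)(C)C(C)(C)C | intermediate
29 | C9 alcohol, C11 and C12 benzyl ethers | c1ccccc1COC[C@]12C[C@@H]3OC(C)(C)O[C@@H]3C(C)(C)[C@]14CC[C@@](C)([C@@H]4OCc4ccccc4)C2O | intermediate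
30 | C9 ketone, C11 and C12 benzyl ethers | c1ccccc1COC[C@]12C[C@@H]3OC(C)(C)O[C@@H]3C(C)(C)[C@]14CC[C@@](C)([C@@H]4OCc4ccccc4)C2=O | intermediate
31 | C9 hydrazone of 30 | c1ccccc1COC[C@]12C[C@@H]3OC(C)(C)O[C@@H]3C(C)(C)[C@]14CC[C@@](C)([C@@H]4OCc4ccccc4)C2=NN | intermediate
32 | C9 diazoalkane | c1ccccc1COC[C@]12C[C@@H]3OC(C)(C)O[C@@H]3C(C)(C)[C@]14CC[C@@](C)([C@@H]4OCc4ccccc4)C2=[N+]=[N-] | intermediate
33 | complete cage: C11 (epimeric) and C12 benzyl ethers, C3/C4 acetonide | c1ccccc1COC[C@]12C[C@@H]3OC(C)(C)O[C@@H]3C(C)(C)[C@]13C[C@@H]1[C@H]2[C@]1(C)[C@@H]3OCc1ccccc1 | intermediate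
34 | cage C11 (epimeric), C12 diol, C3/C4 acetonide | OC[C@]12C[C@@H]3OC(C)(C)O[C@@H]3C(C)(C)[C@]13C[C@@H]1[C@H]2[C@]1(C)[C@@H]3O | intermediate
35 | cage C12 acetate, C11 (epimeric) alcohol, acetonide | CC(=O)OC[C@]12C[C@@H]3OC(C)(C)O[C@@H]3C(C)(C)[C@]13C[C@@H]1[C@H]2[C@]1(C)[C@@H]3O | intermediate
36 | C11 mesylate of 35 | CC(=O)OC[C@]12C[C@@H]3OC(C)(C)O[C@@H]3C(C)(C)[C@]13C[C@@H]1[C@H]2[C@]1(C)[C@@H]3OS(C)(=O)=O | intermediate
37 | cage C11,C12-diacetate with C11 configuration of the target, C3/C4 acetonide | CC(=O)OC[C@]12C[C@@H]3OC(C)(C)O[C@@H]3C(C)(C)[C@]13C[C@@H]1[C@H]2[C@]1(C)[C@H]3OC(C)=O | intermediate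
38 | cage C11,C12-diacetate, C3,C4 cis-diol | CC(=O)OC[C@]12C[C@H](O)[C@H](O)C(C)(C)[C@]13C[C@@H]1[C@H]2[C@]1(C)[C@H]3OC(C)=O | intermediate
39 | CNP0197219.1 (C3, C11, C12 triacetate, C4 alcohol) | CC(=O)OC[C@]12C[C@H](OC(C)=O)[C@H](O)C(C)(C)[C@]13C[C@@H]1[C@H]2[C@]1(C)[C@H]3OC(C)=O | target

## Step count and risks

Total: 29 steps. Longest linear sequence: 28 steps, from (R)-pantolactone 4 (steps 2–29). Step 1 is a one-step side branch.

Least certain steps:

**Step 16 (key step).** The fold may react in part on the enone face syn to the acetonide, because the preference rests on conformational energies rather than a covalent constraint. The excited β-carbon, crowded by C5, may also take a hydrogen from C3 or give up the first bond, which would lower efficiency. Fallback: run the same two bond formations in the ground state. From 23, catalytic Tf2NH or EtAlCl2 in CH2Cl2 at −78 °C should bring about Mukaiyama–Michael addition of C1 to C6, then aldol-type closure of C11 onto the C9 silyloxycarbenium ion. This is the known acid-catalysed Michael–aldol [2+2] of silyl enol ethers with enones. It returns to the route at 24; new compounds on its way: none F0.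

**Step 15.** The dione may be silylated on its other enol (C10 oxygen), the C10 ketone may be converted further to a silyloxydiene by excess triflate, or benzyl alcohol may be eliminated from the β-benzyloxy aldehyde if enolate character develops. Fallback: separate the two events by reagent class. From 22, tBuMe2SiCl and imidazole silylate only the acidic enol and give the mono-silyl diosphenol aldehyde F1. One equivalent of tBuMe2SiOTf with Et3N at −78 °C then converts the aldehyde alone, returning at 23.

**Step 18.** The C10 cation may lose a proton to an alkene. The donor-substituted cyclobutane may also open by fragmentation and the open oxocarbenium ion be captured by the water that ionisation of a hydroxyl releases. Fallback: generate the same cation from an alkene, without a leaving hydroxyl. From 24, Wittig methylenation (Ph3PCH3Br, KOtBu, toluene, 80 °C) gives the exo-methylene cyclobutane F2. Protonation by anhydrous catalytic TfOH in CH2Cl2 at −78 °C installs the C10 methyl and triggers the same 1,2-shift, returning at 26.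

**Step 24 (with its preparation in step 23).** Condensation at C9 may stall, since both faces of the carbonyl are screened by C1, the C10 methyl and the C11 benzyloxy group. The carbene may also insert in part into the ether-activated C12–H bonds or suffer a 1,2-alkyl shift. Fallback: the tosylhydrazone route, in which the diazoalkane forms without oxidant and without water. From 30, TsNHNH2 in toluene at 110 °C with water removal gives the tosylhydrazone F3. Its sodium salt (NaH, diglyme, 150 °C, Bamford–Stevens conditions) loses sulfinate and N2 and returns at 33.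

**Step 27.** The delocalised cation may be captured at C8 or C9 (homoallyl acetates), or on the ring A face after ion-pair return, so that inversion is incomplete. Fallback: correct C11 by a redox equilibration instead of ionisation. From 35, Dess–Martin oxidation gives the cyclopropyl ketone F4. Meerwein–Ponndorf–Verley reduction under equilibrating conditions (Al(OiPr)3, iPrOH, 82 °C) should favour the less crowded alcohol over C7 and at the same time transesterifies the C12 acetate, giving the diol F5. Ac2O with 4-dimethylaminopyridine acetylates both hydroxyls and returns at 37.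

## Further compounds

F0 | step 16 | none | none
F1 | step 15 | mono-silyl diosphenol aldehyde (C11 silyl ether, C9 aldehyde) | c1ccccc1COCC(C=O)C[C@@H]1OC(C)(C)O[C@@H]1C(C)(C)C1=C(O[Si](C)(C)C(C)(C)C)C(=O)CC1
F2 | step 18 | exo-methylene cyclobutane (C10 methylidene analogue of 24) | c1ccccc1COC[C@]12C[C@@H]3OC(C)(C)O[C@@H]3C(C)(C)[C@]14CCC(=C)[C@]4(O[Si](C)(C)C(C)(C)C)C2O[Si](C)(C)C(C)(C)C
F3 | step 24 | C9 tosylhydrazone of 30 | c1ccccc1COC[C@]12C[C@@H]3OC(C)(C)O[C@@H]3C(C)(C)[C@]14CC[C@@](C)([C@@H]4OCc4ccccc4)C2=NNS(=O)(=O)c2ccc(C)cc2
F4 | step 27 | cage C11 ketone, C12 acetate, acetonide | CC(=O)OC[C@]12C[C@@H]3OC(C)(C)O[C@@H]3C(C)(C)[C@]13C[C@@H]1[C@H]2[C@]1(C)C3=O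
F5 | step 27 | cage C11 (target configuration), C12 diol, acetonide | OC[C@]12C[C@@H]3OC(C)(C)O[C@@H]3C(C)(C)[C@]13C[C@@H]1[C@H]2[C@]1(C)[C@H]3O
A1 | alternative 1 | cage-fused 2-ethoxytetrahydropyran with C12 pinacol boronate | CC1(C)OB(C[C@]23C[C@@H](OCC)O[C@@H]4[C@@]2(C(C)(C)C=C)C[C@@H]5[C@H]3[C@]45C)OC1(C)C
A2 | alternative 1 | bromoacetal on the C11 oxygen of the cage with exocyclic alkenylboronate at C1 | BrCC(OCC)O[C@@H]1[C@@]2(C(C)(C)C=C)C[C@@H]3[C@H](C2=CB2OC(C)(C)C(C)(C)O2)[C@]13C
A3 | alternative 2 | cage C11,C12-diacetate with C3/C4 acetonide (identical with 37) | CC(=O)OC[C@]12C[C@@H]3OC(C)(C)O[C@@H]3C(C)(C)[C@]14C[C@@H]5[C@H]2[C@]5(C)[C@H]4OC(C)=O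
A4 | alternative 2 | bicyclo[2.2.1]heptene C9 carboxylic acid (bridgeheads C6 and C8, alkene C10=C11) | CC(=O)OC[C@]12C[C@@H]3OC(C)(C)O[C@@H]3C(C)(C)[C@]14C[C@@H](C(C)=C4)C2C(=O)O
A5 | alternative 3 | spiro[4.5]decenone with ring A alkene | c1ccccc1COC[C@]1(CS(=O)(=O)c2ccccc2)CC=CC(C)(C)[C@]13CC[C@H](C)C3=O
A6 | alternative 3 | cyclopenta-fused 3,4-dihydro-2H-pyran with 2-methylprop-1-enyl group at C3 | c1ccccc1COC[C@]1(CS(=O)(=O)c2ccccc2)C[C@H](C=C(C)C)OC2=C1CC[C@@H]2C
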